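**Retrosynthetic overview**
- Kazinol B ⇒ an open 2-hydroxy-retrochalcone whose ring B carries a 4-O-(1,1-dimethylpropargyl) ether and a 3-O-(1,1-dimethylallyl) ether. One flask operation (heat, then chiral phosphoric acid with Hantzsch ester) forms the C-prenyl group, the 2,2-dimethyl-2H-pyran ring and ring C with its C2 centre.
- Retrochalcone ⇒ Claisen–Schmidt union of a ring B acetophenone with 2,4-dihydroxybenzaldehyde (ring A).
- Ring B acetophenone ⇒ 3',4'-dihydroxyacetophenone, by site-selective O-propargylation of the 4-OH, then palladium-catalysed O-tert-prenylation of the 3-OH.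
- Ring order: rings A and B are bought; the 2,2-dimethyl-2H-pyran ring closes first and ring C (dihydropyran, C2 set as S) second, both in the final operation.

Assumption: the target is the (2S)-flavan written in the SMILES, and the (R)-configured phosphoric acid is taken to give the 2S sense of hydride delivery (its enantiomer is used if the sense proves opposite).

**Step 1**
Reactants: 1 3',4'-dihydroxyacetophenone; 2 3-chloro-3-methylbut-1-yne
Product: 3 1-[3-hydroxy-4-(2-methylbut-3-yn-2-yloxy)phenyl]ethan-1-one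
Conditions: K2CO3 (1.1 equiv), CuCl (2 mol %), acetone, 50 °C, N2
Reagents that add atoms: none
Why: The 4-OH lies para to the acetyl group and is the more acidic phenol, so one equivalent of base gives its phenoxide selectively, which is O-alkylated by the tertiary propargylic chloride through a monovalent-copper acetylide (copper-assisted propargylic etherification), leaving the 3-OH free and creating no stereocenter.

**Step 2**
Reactants: 4 2-methylbut-3-en-2-ol
Product: 5 methyl 2-methylbut-3-en-2-yl carbonate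
Conditions: n-BuLi, THF, −78 °C; then ClCO2Me, −78 °C to rt
Reagents that add atoms: methyl chloroformate, COC(=O)Cl
Why: Deprotonation of the tertiary alcohol and O-acylation of the lithium alkoxide with the chloroformate (alkoxycarbonylation) gives the tertiary allylic carbonate that serves as π-allyl precursor in the next step, with no stereocenter involved.

**Step 3**
Reactants: 3 1-[3-hydroxy-4-(2-methylbut-3-yn-2-yloxy)phenyl]ethan-1-one; 5 methyl 2-methylbut-3-en-2-yl carbonate
Product: 6 1-[3-(2-methylbut-3-en-2-yloxy)-4-(2-methylbut-3-yn-2-yloxy)phenyl]ethan-1-one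
Conditions: Pd(PPh3)4 (3 mol %), THF, 0 °C
Reagents that add atoms: none
Why: Tsuji–Trost O-allylation in which zerovalent palladium ionises the carbonate to a 1,1-dimethyl-π-allyl complex with loss of CO2, the methoxide formed deprotonates the remaining phenol, and at 0 °C the phenoxide attacks the more substituted allyl terminus under kinetic control to give the tertiary (reverse-prenyl) ether without touching the alkyne or the ketone.

**Step 4**
Reactants: 6 1-[3-(2-methylbut-3-en-2-yloxy)-4-(2-methylbut-3-yn-2-yloxy)phenyl]ethan-1-one; 7 2,4-dihydroxybenzaldehyde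
Product: 8 (2E)-3-(2,4-dihydroxyphenyl)-1-[3-(2-methylbut-3-en-2-yloxy)-4-(2-methylbut-3-yn-2-yloxy)phenyl]prop-2-en-1-one
Conditions: KOH (50 % aq), EtOH, rt; then AcOH to pH 6, 0 °C
Reagents that add atoms: none
Why: Claisen–Schmidt (crossed aldol) condensation of the methyl ketone enolate with the non-enolisable aldehyde followed by E1cB dehydration gives the conjugated E-enone, and the tertiary ethers and the terminal alkyne are inert to hydroxide at room temperature, which is kept low so that neither ether rearranges yet.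

**Step 5**
Reactants: 8 (2E)-3-(2,4-dihydroxyphenyl)-1-[3-(2-methylbut-3-en-2-yloxy)-4-(2-methylbut-3-yn-2-yloxy)phenyl]prop-2-en-1-one
Product: 13 kazinol B, via chromene chalcone 9 (not isolated), via dihydrochalcone 10 (not isolated), via lactol 11 (not isolated), via oxocarbenium ion 12 (not isolated)
Conditions: 1,2-dichlorobenzene, 170 °C, argon; then 45 °C, (R)-3,3'-bis(2,4,6-triisopropylphenyl)-1,1'-binaphthyl-2,2'-diyl hydrogen phosphate (10 mol %), diethyl 2,6-dimethyl-1,4-dihydropyridine-3,5-dicarboxylate (Hantzsch ester, 2.5 equiv), 5 Å MS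
Reagents that add atoms: none
Why: Proposed new method: heating first runs two known sigmatropic cascades on ring B side by side, an aromatic Claisen rearrangement of the 1,1-dimethylallyl ether into its only free ortho position (C-prenyl group and free 8-OH) and a propargyl Claisen rearrangement/1,5-hydrogen shift/oxa-6π electrocyclisation of the 1,1-dimethylpropargyl ether (2,2-dimethyl-2H-pyran ring), to give 9, and in the same flask the chiral phosphoric acid then protonates the enone so that the Hantzsch ester transfers hydride to the benzylic β-carbon (10), the ring A 2-OH closes onto the ketone (lactol 11, ring C), and acid-induced loss of water gives oxocarbenium ion 12 as a tight ion pair with the chiral phosphate, which also hydrogen-bonds the second Hantzsch ester and steers its hydride to one face of C2 to set the (2S) centre; the closest known reactions are chiral phosphoric acid/Hantzsch ester transfer hydrogenations of quinolines and benzopyrylium ions and the acid/hydride reductive cyclisation of 3-(2-hydroxyaryl)-1-arylpropan-1-ones to racemic flavans.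

**Compound list**
1 | 1-(3,4-dihydroxyphenyl)ethan-1-one (3',4'-dihydroxyacetophenone) | CC(=O)c1ccc(O)c(O)c1 | starting material
2 | 3-chloro-3-methylbut-1-yne | CC(C)(Cl)C#C | starting material
3 | 1-[3-hydroxy-4-(2-methylbut-3-yn-2-yloxy)phenyl]ethan-1-one | CC(=O)c1ccc(OC(C)(C)C#C)c(O)c1 | intermediate
4 | 2-methylbut-3-en-2-ol | C=CC(C)(C)O | starting material
5 | methyl 2-methylbut-3-en-2-yl carbonate | COC(=O)OC(C)(C)C=C | intermediate
6 | 1-[3-(2-methylbut-3-en-2-yloxy)-4-(2-methylbut-3-yn-2-yloxy)phenyl]ethan-1-one | CC(=O)c1ccc(OC(C)(C)C#C)c(OC(C)(C)C=C)c1 | intermediate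
7 | 2,4-dihydroxybenzaldehyde | O=Cc1ccc(O)cc1O | starting material
8 | (2E)-3-(2,4-dihydroxyphenyl)-1-[3-(2-methylbut-3-en-2-yloxy)-4-(2-methylbut-3-yn-2-yloxy)phenyl]prop-2-en-1-one | O=C(/C=C/c1ccc(O)cc1O)c1ccc(OC(C)(C)C#C)c(OC(C)(C)C=C)c1 | intermediate
9 | (2E)-3-(2,4-dihydroxyphenyl)-1-[8-hydroxy-2,2-dimethyl-7-(3-methylbut-2-en-1-yl)-2H-chromen-6-yl]prop-2-en-1-one (chromene chalcone) | O=C(/C=C/c1ccc(O)cc1O)c1cc2c(c(O)c1CC=C(C)C)OC(C)(C)C=C2 | intermediate
10 | 3-(2,4-dihydroxyphenyl)-1-[8-hydroxy-2,2-dimethyl-7-(3-methylbut-2-en-1-yl)-2H-chromen-6-yl]propan-1-one (dihydrochalcone) | O=C(CCc1ccc(O)cc1O)c1cc2c(c(O)c1CC=C(C)C)OC(C)(C)C=C2 | intermediate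
11 | 2-[8-hydroxy-2,2-dimethyl-7-(3-methylbut-2-en-1-yl)-2H-chromen-6-yl]-3,4-dihydro-2H-chromene-2,7-diol (racemic lactol) | OC1(CCc2ccc(O)cc2O1)c1cc3c(c(O)c1CC=C(C)C)OC(C)(C)C=C3 | intermediate
12 | 7-hydroxy-2-[8-hydroxy-2,2-dimethyl-7-(3-methylbut-2-en-1-yl)-2H-chromen-6-yl]-3,4-dihydrochromenylium (O1=C2 oxocarbenium ion, counter-ion the chiral phosphate) | Oc1ccc2c(c1)[O+]=C(CC2)c1cc3c(c(O)c1CC=C(C)C)OC(C)(C)C=C3 | intermediate
13 | kazinol B, (2S)-2-[8-hydroxy-2,2-dimethyl-7-(3-methylbut-2-en-1-yl)-2H-chromen-6-yl]-3,4-dihydro-2H-chromen-7-ol | CC(C)=CCc1c([C@@H]2CCc3ccc(O)cc3O2)cc2c(c1O)OC(C)(C)C=C2 | target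

**Step count and risks**
Total step count: 5. Longest linear sequence: 4 steps (steps 1, 3, 4 and 5).

Most likely to fail, first: step 5. The asymmetric reductive cyclisation is untested on this hindered ketone with its ortho prenyl group, so conversion and enantioselectivity are uncertain. The prenyl alkene could also capture the oxocarbenium ion in a Prins-type side reaction, and the polyphenolic enone must survive the heating. The fallback sets out from 8 and returns at 13. Only the thermal part is run and chromene chalcone 9 is isolated. Asymmetric transfer hydrogenation with RuCl(p-cymene)[(R,R)-TsDPEN] in HCO2H/Et3N reduces the conjugated C=C and then the ketone to the saturated alcohol (1R)-3-(2,4-dihydroxyphenyl)-1-[8-hydroxy-2,2-dimethyl-7-(3-methylbut-2-en-1-yl)-2H-chromen-6-yl]propan-1-ol F1. An intramolecular Mitsunobu etherification (PPh3, DIAD, THF, 0 °C) through the ring A 2-OH then closes ring C with inversion to give 13, with no cation at C2.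

Second: step 4. The doubly deprotonated aldehyde 7 is a poor electrophile, so the condensation may stall or give a low yield. The fallback sets out from 7 and returns at 9. Aldehyde 7 is protected with chloromethyl methyl ether and iPr2NEt as 2,4-bis(methoxymethoxy)benzaldehyde F2. Claisen–Schmidt condensation of F2 with 6 (KOH, EtOH, rt) gives (2E)-3-[2,4-bis(methoxymethoxy)phenyl]-1-[3-(2-methylbut-3-en-2-yloxy)-4-(2-methylbut-3-yn-2-yloxy)phenyl]prop-2-en-1-one F3. Heating F3 in 1,2-dichlorobenzene at 170 °C, before any acid is used, gives (2E)-3-[2,4-bis(methoxymethoxy)phenyl]-1-[8-hydroxy-2,2-dimethyl-7-(3-methylbut-2-en-1-yl)-2H-chromen-6-yl]prop-2-en-1-one F4. HCl in MeOH at 40 °C then removes both acetals to give 9, which is taken through the reductive half of step 5.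

Third: step 3. The phenol is hindered by the neighbouring tertiary ether, and the kinetic tertiary ether can isomerise to the linear prenyl ether or be lost on the palladium catalyst. The fallback sets out from 3 and returns at 9, building the two ring B groups one after the other without palladium allyl chemistry. Heating 3 (1,2-dichlorobenzene, 170 °C) gives 1-(8-hydroxy-2,2-dimethyl-2H-chromen-6-yl)ethan-1-one F5. Its 8-OH is alkylated with 2 (K2CO3, CuCl, acetone) to give 1-[2,2-dimethyl-8-(2-methylbut-3-yn-2-yloxy)-2H-chromen-6-yl]ethan-1-one F6. Semi-hydrogenation (H2, Pd/CaCO3 poisoned with Pb(OAc)2, quinoline) gives 1-[2,2-dimethyl-8-(2-methylbut-3-en-2-yloxy)-2H-chromen-6-yl]ethan-1-one F7. Aromatic Claisen rearrangement at 140 °C gives 1-[8-hydroxy-2,2-dimethyl-7-(3-methylbut-2-en-1-yl)-2H-chromen-6-yl]ethan-1-one F8. Claisen–Schmidt condensation of F8 with 7 gives 9, which is taken through the reductive half of step 5.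

**Further compounds**
F1 | step 5 | (1R)-3-(2,4-dihydroxyphenyl)-1-[8-hydroxy-2,2-dimethyl-7-(3-methylbut-2-en-1-yl)-2H-chromen-6-yl]propan-1-ol | O[C@H](CCc1ccc(O)cc1O)c1cc2c(c(O)c1CC=C(C)C)OC(C)(C)C=C2
F2 | step 4 | 2,4-bis(methoxymethoxy)benzaldehyde | COCOc1ccc(C=O)c(OCOC)c1
F3 | step 4 | (2E)-3-[2,4-bis(methoxymethoxy)phenyl]-1-[3-(2-methylbut-3-en-2-yloxy)-4-(2-methylbut-3-yn-2-yloxy)phenyl]prop-2-en-1-one | COCOc1ccc(/C=C/C(=O)c2ccc(OC(C)(C)C#C)c(OC(C)(C)C=C)c2)c(OCOC)c1
F4 | step 4 | (2E)-3-[2,4-bis(methoxymethoxy)phenyl]-1-[8-hydroxy-2,2-dimethyl-7-(3-methylbut-2-en-1-yl)-2H-chromen-6-yl]prop-2-en-1-one | COCOc1ccc(/C=C/C(=O)c2cc3c(c(O)c2CC=C(C)C)OC(C)(C)C=C3)c(OCOC)c1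
F5 | step 3 | 1-(8-hydroxy-2,2-dimethyl-2H-chromen-6-yl)ethan-1-one | CC(=O)c1cc(O)c2OC(C)(C)C=Cc2c1
F6 | step 3 | 1-[2,2-dimethyl-8-(2-methylbut-3-yn-2-yloxy)-2H-chromen-6-yl]ethan-1-one | CC(=O)c1cc(OC(C)(C)C#C)c2OC(C)(C)C=Cc2c1
F7 | step 3 | 1-[2,2-dimethyl-8-(2-methylbut-3-en-2-yloxy)-2H-chromen-6-yl]ethan-1-one | CC(=O)c1cc(OC(C)(C)C=C)c2OC(C)(C)C=Cc2c1
F8 | step 3 | 1-[8-hydroxy-2,2-dimethyl-7-(3-methylbut-2-en-1-yl)-2H-chromen-6-yl]ethan-1-one | CC(=O)c1cc2C=CC(C)(C)Oc2c(O)c1CC=C(C)C
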